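Saturday's run shares your flask's 0.10 M of solid substrate, the limiting reagent, but has 2 equiv of coupling partner where you charge 4.00 equiv, half.

| flask | solid substrate | coupling partner | remark | time |
|---|---|---|---|---|
| Wednesday's | 0.050 M | 4 equiv | run made earlier |  |
| Tuesday's | 0.075 M | 4 equiv | run made earlier |  |
| Saturday's | 0.10 M | 2 equiv | run made earlier |  |
| flask | 0.10 M | 4.00 equiv |  | 2.5 d |

| run | time / h | target / % |
|---|---|---|
| Wednesday's | 0.833 | 6.9 |
| Wednesday's | 2.00 | 11.1 |
| Wednesday's | 6.00 | 12.1 |
| Wednesday's | 15.0 | 7.3 |
| Wednesday's | 50.0 | 7.0 |
| Tuesday's | 0.833 | 8.8 |
| Tuesday's | 2.00 | 15.1 |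
| Tuesday's | 6.00 | 13.5 |
| Tuesday's | 15.0 | 8.2 |
| Tuesday's | 50.0 | 7.6 |
| Saturday's | 0.833 | 5.1 |
| Saturday's | 2.00 | 8.4 |
| Saturday's | 6.00 | 11.0 |
| Saturday's | 15.0 | 8.7 |
| Saturday's | 50.0 | 7.0 |

(each reading ± 0.5 percentage points)

- as a solid, counted per litre of solution: solid substrate
- the numbers in the tables scatter with a standard deviation of 0.5 percentage points
- at the start none of the solid substrate is in solution

- the moment within 2.5 d at which there is most target
- the amount of target, in percent of the solid substrate charged, at that time
- the first time at which target reaches 14%, in the same percent, in d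

Saturday's run looks contradictory. Its first reading gives an early slope of 0.0612 /h of the charge, a pace that would turn the charge into target in 16.3 h, shorter than the 50.0 h of its last reading. Yet its highest reading is 11.0%, and it ends at 7.0%. The two numbers agree if target is lost in proportion to the amount standing: it climbs until loss meets gain, so the highest reading is the early slope times a time. That time reads 1.46 h on Wednesday's run, 1.43 h on Tuesday's and 1.80 h on Saturday's. Their mean, 1.56 h, is the holding time, the highest reading divided by the early slope. Taking first order in coupling partner, your flask's slope becomes 0.122 /h of the charge, and my reckoning gives a best of 19.1%.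

The forecast, scaling the peaks, says 18% (15% to 21%) at 0.11 d, with the level reached at 0.055 d, a little below mine, and calls these “extrapolations beyond the tested conditions”.

    starting material + coupling partner → target (k = 1.81 × 10⁻⁴ /M/s)
    starting material → side product (k = 1.25 × 10⁻⁶ /s)
    target ⇌ isomer of the product (K = 13.0, k = 1.99 × 10⁻⁴ /s)
    solid substrate ⇌ starting material, rate k4*(cs4 - [starting material]) while solid is left; crystals form when [starting material] > cs4 (solubility = 0.0730 M, k = 0.00119 /s)

Your flask gives 19.4% at 0.125 d and reaches 14% at 0.0591 d; its best over that slope is 1.58 h, against the holding time of 1.56 h. Up to the best time, when solid substrate stood at 0% and starting material at 54.1%, coupling made target while target passed into isomer of the product, forward half-life 0.97 h. By 1.25 d starting material stood at 0.202%, with target at 7.05% beside 90.8% of isomer. For the neighbour charged with 0.025 M, Wednesday's slope scaled to its coupling partner, times the holding time, gives 6.47%; that flask reached 7.54%.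

(The numbers in the tables come from a simulation with constants of no real substance; noise was put on by code.)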